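The leftover to expect in epsilon, theta and eta is Q. Each is charged with 0.059 M of it against 0.0560 M of D, and the proposed steps spend one D for each E, so D is the limiting reagent. That gives the rule I carry: the ceiling of E, which is the ratio cD/cQ of the charges, here 94.9% of the Q charged. The ratio gives the end state, and the rate then says how close a flask gets in its time.

in all of them: Q 0.059 M

|  | D | X | temperature | remark | time |
|---|---|---|---|---|---|
| Friday's | 0.056 M | 1.2 mM | 48 °C | run made earlier |  |
| Wednesday's | 0.056 M | 5 mM | 64 °C | run made earlier |  |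
| Monday's | 0.028 M | 2.5 mM | 48 °C | run made earlier |  |
| epsilon | 0.0560 M | 2.5 mM | 55 °C |  | 5.0 min |
| theta | 0.0560 M | 2.5 mM | 70 °C |  | 5.0 min |
| eta | 0.0560 M | 2.5 mM | 40 °C |  | 5.0 min |

| run | time / min | E / % | Q / % |
|---|---|---|---|
| Friday's | 0.333 | 5 | 90 |
| Friday's | 0.667 | 11 | 89 |
| Friday's | 1.00 | 17 | 84 |
| Friday's | 2.00 | 27 | 73 |
| Friday's | 4.00 | 43 | 58 |
| Wednesday's | 0.200 | 28 | 65 |
| Wednesday's | 0.417 | 44 | 48 |
| Wednesday's | 0.667 | 63 | 34 |
| Wednesday's | 1.33 | 81 | 15 |
| Wednesday's | 2.50 | 92 | 2 |
| Monday's | 0.333 | 9 | 89 |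
| Monday's | 1.00 | 13 | 81 |
| Monday's | 2.00 | 24 | 73 |
| Monday's | 3.00 | 29 | 66 |
| Monday's | 4.00 | 34 | 62 |

(scatter of a reading: 2 percentage points)

- steps that have been proposed: Q + X -> J; D <-> G; D + L -> Z; Z <-> X + E; J -> L

1. the flask that comes out highest in amount of E, in percent of the Q charged, or "all alike" when all lie within 1.5 percentage points (epsilon / theta / eta / all alike)
2. E at the end, in percent of the Q charged, epsilon
3. E at the end, in percent of the Q charged, theta
4. E at the end, in percent of the Q charged, eta

Which numbers must I know well? The charges come first: the ceiling is a ratio, so an error in cD or cQ passes into it in the same proportion. Monday's shows the scale, since 0.028 M of D brings its ceiling down to 47.5%. X, temperature and time do not enter the ratio. Wednesday's reads 92% at 2.50 min with 5 mM of X, give or take 2 percentage points. Theta has 2.5 mM of X for 5.0 min, the same product of X and time, and it runs at 70 °C, hotter than Wednesday's 64 °C. So if the rate follows X, I put theta just under the ceiling, in a window of about 2.9 points above that reading. In epsilon and eta the temperature is the number to watch, and with equal X and time I expect theta highest.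

The forecast names theta as highest, with 77% for epsilon, 91% for theta and 51% for eta, and states “D caps E at 95%”.

The flask gives theta as highest, with 93.5% there, 83.4% in epsilon and 51.8% in eta.

    Q + X → J (k = 34.0 /M/s, Ea = 53.0 kJ/mol)
    D ⇌ G (K = 1.50, k = 0.340 /s, Ea = 78.0 kJ/mol, ΔH = −27.0 kJ/mol)
    D + L → Z (k = 32.0 /M/s, Ea = 46.0 kJ/mol)
    Z ⇌ X + E (K = 0.0210 M, k = 160 /s, Ea = 75.0 kJ/mol, ΔH = −57.0 kJ/mol)
    J → L (k = 13.0 /s, Ea = 87.0 kJ/mol)
    (constants at 70 °C)

Theta stops 1.4 points under the ceiling at 93.5%, inside my window, and epsilon left for 50.0 min stands at 94.9%. Now take epsilon with 0.014 M of D instead. The same ratio puts its ceiling at 23.7%, and this neighbour gives 22.5% of E at 5.00 min. There 1.35% of the D charge and 5.63 × 10⁻⁴ M of G remain, while Q stands at 73.3% of its charge.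

(Readings and results were computed on assumed constants; noise was put on by code.)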